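**Retrosynthetic overview**
1. The C15 caffeate is built last from the malonic half ester of the 15-hydroxy-19-oic acid and 3,4-dihydroxybenzaldehyde (Knoevenagel–Doebner, free catechol). The C19 acid comes from a C19 CH2OSi group, and a temporary C3 oxygen is removed by Barton–McCombie deoxygenation.
2. Key disconnections C4–C5 and C9–C10: one Lewis-acid cascade on an open-chain (3S,4R)-epoxy (Z)-ene allylsilane closes ring A first (C4–C5), then ring B (C9–C10), and ends by loss of silicon as the C8=C17 methylene.
3. Enabling feature: quaternary C4, the C5–C10 fusion bond, C9 and the exocyclic C8=C17 methylene are spaced as in a head-to-tail 1,5-diene. The cis fusion of rings A and B (H5 syn to C20) maps onto a (Z)-C5=C10 alkene, C11 anti to C20 onto a C8=C9 alkene with C7 and C11 trans, and axial C19 onto the epoxide of a (Z)-allylic alcohol, all through chair/chair anti additions.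
4. The open chain comes from (S)-citronellol (C9, C11–C16), a silylallyl Grignard reagent (C7, C8, C17), an Eschenmoser–Claisen rearrangement (C5, C6), an iodo-Wittig reaction (C10, C20), a B-alkyl Suzuki coupling with a (Z)-dienol (C1–C4, C18, C19) and a Sharpless epoxidation.

Key step: step 12

Assumption: labdane numbering (C1–C20) is used throughout; the target is read as 4S,5S,9R,10R,13S, i.e. a cis-fused decalin with H5, H9, C19 and C20 on one face (called β) and the C9 side chain on the other.

**Step 1**
Reactants: 1 (S)-citronellol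
Product: 2 tert-butyl{[(3S)-3,7-dimethyloct-6-en-1-yl]oxy}diphenylsilane
Conditions: TBDPSCl, imidazole, CH2Cl2, 0 °C to rt
Reagents that add atoms: tert-butyl(chloro)diphenylsilane, CC(C)(C)[Si](Cl)(c1ccccc1)c1ccccc1
Why: Standard silylation of a primary alcohol; the TBDPS ether should survive ozone, organometallic reagents, the Lewis acid of step 12 and the later selective cleavage of a TBS ether.

**Step 2**
Reactants: 2 tert-butyl{[(3S)-3,7-dimethyloct-6-en-1-yl]oxy}diphenylsilane
Product: 4 (4S)-6-[(tert-butyldiphenylsilyl)oxy]-4-methylhexanal, via secondary ozonide 3 (not isolated)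
Conditions: O3, CH2Cl2, −78 °C; then PPh3, −78 °C to rt
Reagents that add atoms: ozone, [O-][O+]=O
Why: Ozonolysis with reductive work-up cleaves the only C=C bond and leaves the aldehyde carbon that becomes C9; the C13 stereocentre is remote and untouched.

**Step 3**
Reactants: 4 (4S)-6-[(tert-butyldiphenylsilyl)oxy]-4-methylhexanal; 5 (2-bromoallyl)trimethylsilane
Product: 7 (3RS,6S)-8-[(tert-butyldiphenylsilyl)oxy]-6-methyl-2-[(trimethylsilyl)methyl]oct-1-en-3-ol, via alkenyl Grignard reagent 6 (not isolated)
Conditions: 5, Mg, THF, reflux; then 4, −78 to 0 °C; aq. NH4Cl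
Reagents that add atoms: none
Why: Grignard 1,2-addition to the aldehyde brings in C7, C8 and the silylmethyl carbon C17; the carbinol centre forms as a mixture that is erased in step 4.

**Step 4**
Reactants: 7 (3RS,6S)-8-[(tert-butyldiphenylsilyl)oxy]-6-methyl-2-[(trimethylsilyl)methyl]oct-1-en-3-ol
Product: 8 (4Z,8S)-10-[(tert-butyldiphenylsilyl)oxy]-N,N,8-trimethyl-4-[(trimethylsilyl)methyl]dec-4-enamide
Conditions: CH3C(OMe)2NMe2, xylenes, 140 °C
Reagents that add atoms: N,N-dimethylacetamide dimethyl acetal, CC(OC)(OC)N(C)C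
Why: Eschenmoser–Claisen rearrangement through a chair with the C9 alkyl chain equatorial forms the C6–C7 bond and the trisubstituted C8=C9 alkene with C11 trans to C7, under neutral conditions that spare the allylsilane.

**Step 5**
Reactants: 8 (4Z,8S)-10-[(tert-butyldiphenylsilyl)oxy]-N,N,8-trimethyl-4-[(trimethylsilyl)methyl]dec-4-enamide
Product: 9 (4Z,8S)-10-[(tert-butyldiphenylsilyl)oxy]-8-methyl-4-[(trimethylsilyl)methyl]dec-4-enal
Conditions: Cp2Zr(H)Cl, THF, rt; then H2O
Reagents that add atoms: none
Why: Cp2Zr(H)Cl reduces tertiary amides chemoselectively to aldehydes through a stable zirconated hemiaminal, so over-reduction is avoided and the trisubstituted alkene is not touched.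

**Step 6**
Reactants: 9 (4Z,8S)-10-[(tert-butyldiphenylsilyl)oxy]-8-methyl-4-[(trimethylsilyl)methyl]dec-4-enal
Product: 10 tert-butyl{[(3S,6Z,10Z)-11-iodo-3-methyl-7-[(trimethylsilyl)methyl]dodeca-6,10-dien-1-yl]oxy}diphenylsilane
Conditions: EtPPh3I, n-BuLi, THF, rt; I2, −78 °C; NaN(SiMe3)2, −20 °C; then 9, −78 °C to rt
Reagents that add atoms: ethyltriphenylphosphonium iodide, CC[P+](c1ccccc1)(c1ccccc1)c1ccccc1.[I-]; iodine, II
Why: Stork–Zhao-type Wittig olefination with the α-iodo ylide should give the (Z)-2-iodo-2-alkene (iodine cis to C6), which fixes the later (Z)-C5=C10 geometry and adds C10 and C20.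

**Step 7**
Reactants: 11 propargyl alcohol
Product: 13 (Z)-3-iodo-2-methylprop-2-en-1-ol, via alkenylmagnesium alkoxide 12 (not isolated)
Conditions: MeMgBr (2.5 equiv), CuI (10 mol%), THF, −20 °C to rt; then I2, −78 to 0 °C
Reagents that add atoms: methylmagnesium bromide, C[Mg]Br; iodine, II
Why: Alkoxide-directed, copper-catalysed anti-carbomagnesiation followed by iodinolysis with retention places CH2OH (C19) and iodine cis on the new alkene and brings in the C18 methyl.

**Step 8**
Reactants: 13 (Z)-3-iodo-2-methylprop-2-en-1-ol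
Product: 14 (2Z)-2-methylpenta-2,4-dien-1-ol
Conditions: vinylboronic acid pinacol ester, Pd(PPh3)4 (5 mol%), aq. K2CO3, THF, 65 °C
Reagents that add atoms: 4,4,5,5-tetramethyl-2-vinyl-1,3,2-dioxaborolane, C=CB1OC(C)(C)C(C)(C)O1
Why: Suzuki–Miyaura coupling proceeds with retention of alkene geometry and gives the (Z)-dienol that carries C1–C4, C18 and C19.

**Step 9**
Reactants: 14 (2Z)-2-methylpenta-2,4-dien-1-ol; 10 tert-butyl{[(3S,6Z,10Z)-11-iodo-3-methyl-7-[(trimethylsilyl)methyl]dodeca-6,10-dien-1-yl]oxy}diphenylsilane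
Product: 16 (2Z,6Z,10Z,14S)-16-[(tert-butyldiphenylsilyl)oxy]-2,6,14-trimethyl-10-[(trimethylsilyl)methyl]hexadeca-2,6,10-trien-1-ol, via bis-boron adduct 15 (not isolated)
Conditions: 14, 9-BBN (2.2 equiv), THF, 0 °C to rt; then 10, Pd(dppf)Cl2 (5 mol%), AsPh3, Cs2CO3, DMF/H2O, rt
Reagents that add atoms: none
Why: One equivalent of 9-BBN caps the hydroxyl and the second hydroborates only the monosubstituted alkene terminus (anti-Markovnikov); B-alkyl Suzuki–Miyaura coupling with the alkenyl iodide then forms C1–C10 with retention of both Z alkenes.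

**Step 10**
Reactants: 16 (2Z,6Z,10Z,14S)-16-[(tert-butyldiphenylsilyl)oxy]-2,6,14-trimethyl-10-[(trimethylsilyl)methyl]hexadeca-2,6,10-trien-1-ol
Product: 17 {(2R,3S)-3-[(3Z,7Z,11S)-13-[(tert-butyldiphenylsilyl)oxy]-3,11-dimethyl-7-[(trimethylsilyl)methyl]trideca-3,7-dien-1-yl]-2-methyloxiran-2-yl}methanol
Conditions: Ti(OiPr)4, diethyl D-(−)-tartrate, t-BuOOH, 4 Å MS, CH2Cl2, −20 °C
Reagents that add atoms: tert-butyl hydroperoxide, CC(C)(C)OO
Why: Sharpless asymmetric epoxidation is directed by the allylic hydroxyl and so touches only the C3=C4 alkene; the D-(−)-tartrate should deliver oxygen to the face that gives the (3S,4R)-epoxide (labdane numbering), setting C3 and C4, with the somewhat lower selectivity usual for Z-2-methyl-2-alkenols.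

**Step 11**
Reactants: 17 the (2R,3S)-epoxy alcohol
Product: 18 tert-butyldimethylsilyl ether of 17
Conditions: TBSCl, imidazole, CH2Cl2, 0 °C to rt
Reagents that add atoms: tert-butyl(chloro)dimethylsilane, CC(C)(C)[Si](C)(C)Cl
Why: Silylation removes the free hydroxyl, which would otherwise chelate the Lewis acid and steer epoxide opening towards C3.

**Step 12**
Reactants: 18 (3S,4R)-epoxy (Z)-ene allylsilane, C19 OTBS, C15 OTBDPS
Product: 19 (3S,4S,5S,9R,10R,13S)-cis-fused bicyclic alcohol (labdane numbering): 3β-OH, C19 OTBS, C15 OTBDPS, C8=C17 exocyclic alkene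
Conditions: MeAlCl2 (2 equiv), CH2Cl2, −78 °C; Et3N/MeOH quench, then aq. potassium sodium tartrate
Reagents that add atoms: none
Why: MeAlCl2 activates the epoxide, whose C4–O bond is opened with inversion by the C5=C10 π bond (ring A, 6-endo with respect to both epoxide and alkene), the developing C10 cation is captured anti by C9 of the allylsilane (ring B, 6-endo-trig), and the β-silyl cation at C8 loses Me3Si+ so that only the C8=C17 alkene can form. The closest known reaction type is the Lewis-acid epoxy-polyene (epoxy-allylsilane) bicyclization under Stork–Eschenmoser control, in which E alkenes give trans- and Z alkenes cis-fused rings and 4-(alkoxymethyl) epoxides are established initiators. C4 is set by SN2-like inversion of the Sharpless epoxide (the CH2OTBS group, cis to C2 on the oxirane, becomes axial C19) and C3 keeps its configuration with the oxygen equatorial. C5 and C10 follow from anti addition across the (Z)-C5=C10 alkene in a chair for ring A, which puts C6 axial and gives the cis fusion with H5, C20 and C19 on one face; the epoxide configuration selects the alkene face and hence the absolute configuration. C9 is set by a chair for ring B with the C11 chain equatorial, a consequence of C11 being trans to C7 on the C8=C9 alkene, so that C11 ends anti to C20. The step needs opening at tertiary C4 and not C3 (the silyl ether prevents chelation), capture of each cation faster than hydride shift or ring flip (nucleophilic allylsilane, −78 °C), and no protodesilylation (MeAlCl2 also scavenges protons).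

**Step 13**
Reactants: 19 the cis-fused bicyclic 3β-alcohol
Product: 20 3-O-(imidazol-1-ylthiocarbonyl) derivative of 19
Conditions: 1,1′-thiocarbonyldiimidazole, DMAP (cat.), ClCH2CH2Cl, 80 °C
Reagents that add atoms: 1,1′-thiocarbonyldiimidazole, S=C(n1ccnc1)n1ccnc1
Why: Thiocarbonylation under neutral conditions (first half of the Barton–McCombie deoxygenation) avoids an alkoxide that could trigger 1,5-migration of the neighbouring TBS group.

**Step 14**
Reactants: 20 the 3-O-thiocarbonylimidazolide
Product: 21 (4S,5S,9R,10R,13S)-3-deoxy bicycle: C19 OTBS, C15 OTBDPS, C8=C17 alkene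
Conditions: Bu3SnH, AIBN (cat.), toluene, 110 °C
Reagents that add atoms: none
Why: Barton–McCombie radical deoxygenation removes the C3 oxygen that served only as the cyclization trigger; the secondary C3 radical has no easy cyclization or fragmentation path and no stereocentre is affected.

**Step 15**
Reactants: 21 the 3-deoxy bis-silyl ether
Product: 22 C19 primary alcohol (C15 OTBDPS retained)
Conditions: HF·pyridine, pyridine, THF, 0 °C to rt
Reagents that add atoms: none
Why: Buffered HF·pyridine should cleave the TBS ether much faster than the TBDPS ether and does not isomerize the exocyclic alkene.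

**Step 16**
Reactants: 22 the C19 alcohol
Product: 23 C19 aldehyde
Conditions: Dess–Martin periodinane, NaHCO3, CH2Cl2, rt
Reagents that add atoms: none
Why: Dess–Martin oxidation converts the hindered neopentyl alcohol into the non-enolizable aldehyde under near-neutral conditions that leave the alkene and the silyl ether alone.

**Step 17**
Reactants: 23 the C19 aldehyde
Product: 24 (4S,5S,9R,10R,13S)-15-[(tert-butyldiphenylsilyl)oxy] 19-carboxylic acid
Conditions: NaClO2, NaH2PO4, 2-methyl-2-butene, t-BuOH/H2O, rt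
Reagents that add atoms: sodium chlorite, [Na+].[O-]Cl=O
Why: Pinnick oxidation gives the C19 acid; 2-methyl-2-butene scavenges HOCl and so protects the exocyclic alkene.

**Step 18**
Reactants: 24 the silyl-protected acid
Product: 25 (1S,4aR,5R,8aS)-5-[(3S)-5-hydroxy-3-methylpentyl]-1,4a-dimethyl-6-methylidenedecahydronaphthalene-1-carboxylic acid
Conditions: Bu4NF, THF, rt; dilute HCl work-up
Reagents that add atoms: none
Why: Fluoride cleaves the remaining silyl ether; the hindered tertiary carboxylic acid is inert.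

**Step 19**
Reactants: 25 the 15-hydroxy-19-oic acid; 26 Meldrum's acid
Product: 27 15-O-(carboxyacetyl) derivative of 25 (malonic half ester)
Conditions: toluene, 100 °C
Reagents that add atoms: none
Why: Thermolysis of Meldrum's acid gives an acylketene equivalent that acylates the unhindered primary alcohol, while the tertiary neopentyl C19 acid does not compete.

**Step 20**
Reactants: 27 the malonic half ester; 28 3,4-dihydroxybenzaldehyde
Product: 29 target, the (E)-caffeate of 25
Conditions: pyridine, piperidine (cat.), 50 °C, argon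
Reagents that add atoms: none
Why: Knoevenagel–Doebner condensation with decarboxylation should give the (E)-cinnamate directly with the free catechol, so no phenol protection is needed; the C19 acid and the exocyclic alkene are inert to pyridine/piperidine.

**Compound list**
1 | (S)-citronellol, (3S)-3,7-dimethyloct-6-en-1-ol | CC(C)=CCC[C@H](C)CCO | starting material
2 | tert-butyl{[(3S)-3,7-dimethyloct-6-en-1-yl]oxy}diphenylsilane | CC(C)=CCC[C@H](C)CCO[Si](c1ccccc1)(c1ccccc1)C(C)(C)C | intermediate
3 | secondary ozonide (1,2,4-trioxolane) of 2 | CC1(C)OOC(CC[C@H](C)CCO[Si](c2ccccc2)(c2ccccc2)C(C)(C)C)O1 | intermediate (not isolated)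
4 | (4S)-6-[(tert-butyldiphenylsilyl)oxy]-4-methylhexanal | O=CCC[C@H](C)CCO[Si](c1ccccc1)(c1ccccc1)C(C)(C)C | intermediate
5 | (2-bromoallyl)trimethylsilane | C=C(Br)C[Si](C)(C)C | starting material
6 | [3-(trimethylsilyl)prop-1-en-2-yl]magnesium bromide | C=C([Mg]Br)C[Si](C)(C)C | intermediate (not isolated)
7 | (3RS,6S)-8-[(tert-butyldiphenylsilyl)oxy]-6-methyl-2-[(trimethylsilyl)methyl]oct-1-en-3-ol | C=C(C[Si](C)(C)C)C(O)CC[C@H](C)CCO[Si](c1ccccc1)(c1ccccc1)C(C)(C)C | intermediate
8 | (4Z,8S)-10-[(tert-butyldiphenylsilyl)oxy]-N,N,8-trimethyl-4-[(trimethylsilyl)methyl]dec-4-enamide | CN(C)C(=O)CC/C(C[Si](C)(C)C)=C/CC[C@H](C)CCO[Si](c1ccccc1)(c1ccccc1)C(C)(C)C | intermediate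
9 | (4Z,8S)-10-[(tert-butyldiphenylsilyl)oxy]-8-methyl-4-[(trimethylsilyl)methyl]dec-4-enal | O=CCC/C(C[Si](C)(C)C)=C/CC[C@H](C)CCO[Si](c1ccccc1)(c1ccccc1)C(C)(C)C | intermediate
10 | tert-butyl{[(3S,6Z,10Z)-11-iodo-3-methyl-7-[(trimethylsilyl)methyl]dodeca-6,10-dien-1-yl]oxy}diphenylsilane | C/C(I)=C/CC/C(C[Si](C)(C)C)=C/CC[C@H](C)CCO[Si](c1ccccc1)(c1ccccc1)C(C)(C)C | intermediate
11 | propargyl alcohol | C#CCO | starting material
12 | bromomagnesium (Z)-3-(bromomagnesio)-2-methylprop-2-en-1-olate | Br[Mg]OC/C(C)=C\[Mg]Br | intermediate (not isolated)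
13 | (Z)-3-iodo-2-methylprop-2-en-1-ol | OC/C(C)=C\I | intermediate
14 | (2Z)-2-methylpenta-2,4-dien-1-ol | C=C/C=C(C)\CO | intermediate
15 | B-alkyl, O-boryl bis(9-BBN) adduct of 14 | B1(CC/C=C(C)\COB2C3CCCC2CCC3)C2CCCC1CCC2 | intermediate (not isolated)
16 | (2Z,6Z,10Z,14S)-16-[(tert-butyldiphenylsilyl)oxy]-2,6,14-trimethyl-10-[(trimethylsilyl)methyl]hexadeca-2,6,10-trien-1-ol | OC/C(C)=C\CC/C(C)=C\CC/C(C[Si](C)(C)C)=C/CC[C@H](C)CCO[Si](c1ccccc1)(c1ccccc1)C(C)(C)C | intermediate
17 | {(2R,3S)-3-[(3Z,7Z,11S)-13-[(tert-butyldiphenylsilyl)oxy]-3,11-dimethyl-7-[(trimethylsilyl)methyl]trideca-3,7-dien-1-yl]-2-methyloxiran-2-yl}methanol | OC[C@@]1(C)O[C@H]1CC/C(C)=C\CC/C(C[Si](C)(C)C)=C/CC[C@H](C)CCO[Si](c1ccccc1)(c1ccccc1)C(C)(C)C | intermediate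
18 | tert-butyldimethylsilyl ether of 17 | CC(C)(C)[Si](C)(C)OC[C@@]1(C)O[C@H]1CC/C(C)=C\CC/C(C[Si](C)(C)C)=C/CC[C@H](C)CCO[Si](c1ccccc1)(c1ccccc1)C(C)(C)C | intermediate
19 | (3S,4S,5S,9R,10R,13S)-cis-fused bicyclic 3β-alcohol, C19 OTBS, C15 OTBDPS, 8(17)-ene | C=C1CC[C@H]2[C@](C)(CC[C@H](O)[C@]2(C)CO[Si](C)(C)C(C)(C)C)[C@@H]1CC[C@H](C)CCO[Si](c1ccccc1)(c1ccccc1)C(C)(C)C | intermediate
20 | 3-O-(imidazol-1-ylthiocarbonyl) derivative of 19 | C=C1CC[C@H]2[C@](C)(CC[C@H](OC(=S)n3ccnc3)[C@]2(C)CO[Si](C)(C)C(C)(C)C)[C@@H]1CC[C@H](C)CCO[Si](c1ccccc1)(c1ccccc1)C(C)(C)C | intermediate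
21 | (4S,5S,9R,10R,13S)-3-deoxy bicycle, C19 OTBS, C15 OTBDPS | C=C1CC[C@H]2[C@](C)(CCC[C@]2(C)CO[Si](C)(C)C(C)(C)C)[C@@H]1CC[C@H](C)CCO[Si](c1ccccc1)(c1ccccc1)C(C)(C)C | intermediate
22 | C19 alcohol, C15 OTBDPS | C=C1CC[C@H]2[C@](C)(CCC[C@]2(C)CO)[C@@H]1CC[C@H](C)CCO[Si](c1ccccc1)(c1ccccc1)C(C)(C)C | intermediate
23 | C19 aldehyde, C15 OTBDPS | C=C1CC[C@H]2[C@](C)(CCC[C@]2(C)C=O)[C@@H]1CC[C@H](C)CCO[Si](c1ccccc1)(c1ccccc1)C(C)(C)C | intermediate
24 | C19 carboxylic acid, C15 OTBDPS | C=C1CC[C@H]2[C@](C)(CCC[C@]2(C)C(=O)O)[C@@H]1CC[C@H](C)CCO[Si](c1ccccc1)(c1ccccc1)C(C)(C)C | intermediate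
25 | (1S,4aR,5R,8aS)-5-[(3S)-5-hydroxy-3-methylpentyl]-1,4a-dimethyl-6-methylidenedecahydronaphthalene-1-carboxylic acid | C=C1CC[C@H]2[C@](C)(CCC[C@]2(C)C(=O)O)[C@@H]1CC[C@H](C)CCO | intermediate
26 | Meldrum's acid, 2,2-dimethyl-1,3-dioxane-4,6-dione | CC1(C)OC(=O)CC(=O)O1 | starting material
27 | 15-O-(carboxyacetyl) derivative of 25 | C=C1CC[C@H]2[C@](C)(CCC[C@]2(C)C(=O)O)[C@@H]1CC[C@H](C)CCOC(=O)CC(=O)O | intermediate
28 | 3,4-dihydroxybenzaldehyde | O=Cc1ccc(O)c(O)c1 | starting material
29 | target, 15-O-[(E)-caffeoyl] derivative of 25 | C=C1CC[C@H]2[C@](C)(CCC[C@]2(C)C(=O)O)[C@@H]1CC[C@H](C)CCOC(=O)/C=C/c1ccc(O)c(O)c1 | target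

**Total step count:** 20 (steps 7 and 8 form the short side branch).
**Longest linear sequence:** 18 steps from (S)-citronellol (steps 1–6 and 9–20).

**Steps most likely to fail**

Step 12 (key cascade). The epoxide may ionize ahead of π-participation and undergo a 1,2-hydride shift. The allylsilane may be protodesilylated by adventitious acid. The C10 cation may live long enough for ring flip before capture. Each of these would cost yield or erode the cis fusion and the C9 configuration. Fallback, setting out from 17 and returning at 19: the unprotected epoxy alcohol 17 is cyclized without any metal Lewis acid, by hydrogen-bond activation in 1,1,1,3,3,3-hexafluoropropan-2-ol with catalytic Ph4PBF4 at 0 °C. This is a known way to run epoxide-initiated polyene cyclizations in a strongly ionizing, non-nucleophilic medium, and the silyl group is transferred to the solvent. It should give the cis-fused bicyclic 3,19-diol F1. Silylation of the primary hydroxyl of F1 with TBSCl/imidazole at low temperature then gives 19, so that protection follows ring formation instead of preceding it.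

Step 9 (hydroboration and B-alkyl coupling). Hydroboration of the conjugated dienol may be unselective (addition across the diene or double hydroboration), and transmetalation of the O-borylated borane may be slow. Fallback, setting out from 10 and 13 and returning at 16: the roles of the partners are exchanged. Alkenyl iodide 10 is vinylated with vinylboronic acid pinacol ester (Pd(PPh3)4, aq. K2CO3) to the (Z)-configured 2-methyl-1,3-diene F2. Its monosubstituted terminus is hydroborated with 9-BBN to the homoallylic alkylborane F3. This borane is coupled under the step 9 conditions with the hydroxy alkenyl iodide 13, forming the C2–C3 bond and giving 16.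

Step 10 (asymmetric epoxidation). Facial discrimination may be incomplete on the Z-trisubstituted allylic alcohol, and the minor epoxide would lead to a core diastereomer that is hard to remove because C13 is remote. Fallback, setting out from 14 and returning at 18: the epoxide is installed on the small fragment before the union. Sharpless epoxidation of 14 with the same D-(−)-tartrate gives the vinyl epoxy alcohol F4. It is trapped in situ with 4-nitrobenzoyl chloride as the 4-nitrobenzoate F5, which should be recrystallizable to enantiopurity. Methanolysis (K2CO3, MeOH) back to F4 and silylation give the TBS ether F6. Hydroboration of its vinyl group with 9-BBN gives the epoxy alkylborane F7, and B-alkyl Suzuki–Miyaura coupling with 10 under the step 9 conditions gives 18 directly.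

**Further compounds**
F1 | step 12 | (3S,4S,5S,9R,10R,13S)-cis-fused bicyclic 3,19-diol, C15 OTBDPS, 8(17)-ene | C=C1CC[C@H]2[C@](C)(CC[C@H](O)[C@]2(C)CO)[C@@H]1CC[C@H](C)CCO[Si](c1ccccc1)(c1ccccc1)C(C)(C)C
F2 | step 9 | tert-butyl{[(3S,6Z,10Z)-3,11-dimethyl-7-[(trimethylsilyl)methyl]trideca-6,10,12-trien-1-yl]oxy}diphenylsilane | C=C/C(C)=C\CC/C(C[Si](C)(C)C)=C/CC[C@H](C)CCO[Si](c1ccccc1)(c1ccccc1)C(C)(C)C
F3 | step 9 | 9-BBN alkylborane from terminal hydroboration of F2 | B1(CC/C(C)=C\CC/C(C[Si](C)(C)C)=C/CC[C@H](C)CCO[Si](c2ccccc2)(c2ccccc2)C(C)(C)C)C2CCCC1CCC2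
F4 | step 10 | [(2R,3S)-3-ethenyl-2-methyloxiran-2-yl]methanol | OC[C@@]1(C)O[C@H]1C=C
F5 | step 10 | [(2R,3S)-3-ethenyl-2-methyloxiran-2-yl]methyl 4-nitrobenzoate | O=C(OC[C@@]1(C)O[C@H]1C=C)c1ccc([N+](=O)[O-])cc1
F6 | step 10 | tert-butyl{[(2R,3S)-3-ethenyl-2-methyloxiran-2-yl]methoxy}dimethylsilane | CC(C)(C)[Si](C)(C)OC[C@@]1(C)O[C@H]1C=C
F7 | step 10 | 9-BBN alkylborane from hydroboration of F6 | CC(C)(C)[Si](C)(C)OC[C@@]1(C)O[C@H]1CCB1C2CCCC1CCC2
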